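Ask how much J stands after 40 h in the flask charged with 0.25 M of E. L dissolves as Z, E with Z over G gives J, and E also turns G into D.

| setting | north-east | south-west | flask |
|---|---|---|---|
| E | 0.35 M | 0.55 M | 0.25 M |
| L | 49 mM (held) | 49 mM (held) | 49 mM (held) |
| G | 0.5 mol% | 0.5 mol% | 0.5 mol% |
| remark | run made earlier | run made earlier |  |
| time |  |  | 40 h |

- north-east (time / h: J / %, E / %): 2.00: 3.3, 94.2; 3.00: 7.6, 92.8; 4.00: 9.1, 90.6; 6.00: 13.1, 85.8; 10.0: 24.6, 76.9; 15.0: 32.5, 67.3; 25.0: 45.0, 52.1
- south-west (time / h: J / %, E / %): 3.00: 7.9, 90.3; 6.00: 16.4, 82.8; 10.0: 25.7, 73.2; 15.0: 34.3, 65.8; 20.0: 41.8, 58.1; 25.0: 47.9, 51.8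

(each reading ± 1 percentage point)

- the J standing at 40 h, as a percentage of the E charged
- concentration of Z in solution at 40 h, in percent of saturation

- at the start none of Z is dissolved
- the analysis behind the earlier runs scatters by 1 percentage point, standard deviation
- reactions considered so far: L <-> Z; E + Z + G -> G + J; E + G -> D

Work in logarithms. Take s, the decades of E lost per hour: log10(E charged / E left) / time. The bench rule (pseudo-first-order) holds s constant. Read s over the first 10.0 h of each earlier run:

s, north-east = 0.0114 h⁻¹; s, south-west = 0.0135 h⁻¹

n = log10(ratio of s) / log10(ratio of charges) = 0.381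

This n, the power of the E charge that s follows at fixed loading and fixed L, is a reading and carries the scatter. Scaled to the flask:

s, flask = 0.0100 h⁻¹

Held constant in the flask, that gives 0.400 decades, so J near 60.2%, with G able to take at most 0.5 mol% of E as D.

But the flask's time is 1.60 times that of the last reading in either run. Let b be the mean s up to that reading divided by the early s. The south-west run reads 0.843, lower than the north-east 0.993. Take the stronger bend as an estimate, though it is read at 25.0 h in a run with more E:

decades = s × time × b = 0.339, so E left 45.8% and J 54.1%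

The forecast stands a little lower, at 52% of J with Z at 96% of saturation, holding that “gas supply partly limits the reaction”.

The flask gives 53.5% of J and Z at 95.5% of saturation; its 46% of E left is 0.335 decades.

    L ⇌ Z, rate k1*(csat - [Z]) (kL = 0.775 h⁻¹)
    E + Z + G → G + J (k = 575 M⁻² h⁻¹)
    E + G → D (k = 0.127 M⁻¹ h⁻¹)

In the flask, L passed into Z with 74% of its turnover up to 40 h done by 20.0 h, while Z rose from none to 81.4% of saturation at 4.00 h and 91.4% at 20.0 h. The conversion to J had done half of its turnover up to 40 h by 13.8 h, while G fell to 59.9% of the G charged at 20.0 h and 42.4% at 40.0 h, the rest standing as D.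

Take a neighbour flask with 0.42 M of E, same loading and time: n gives s = 0.0122 h⁻¹, so 0.412 decades and J 61.3%. Computed, it holds 58.9% of J and 41% of E.

The earlier runs and the new flask are calculated for substances that don't exist; scatter was added.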